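**Retrosynthetic overview**

1. Target 13 is taken back to its bis-N-Boc form 12. The (E)-CH=CH–indolyl arm on the quaternary ring carbon is cut at the vinyl–aryl bond (Suzuki–Miyaura) to give alkenylboronate 11 and bromide 4, and 11 is traced to aldehyde 9 (boron–Wittig).
2. Enabling feature: in the central 1,4-dimethylcyclohex-3-ene ring (C1 quaternary with Me and the arm; C2–H with indol-5-yl; C3=C4–Me; C5H2; C6H2) the only double bond lies opposite the C1–C6 edge and the aryl-bearing C2 is allylic. This is a Diels–Alder retron: C2–C3–C4–C5 is an (E)-1-(indol-5-yl)-3-methylbuta-1,3-diene and C6H2=C1(Me)X is a 1,1-disubstituted dienophile.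
3. With X = (E)-2-(indol-5-yl)vinyl the target is the endo [4+2] homodimer of one dienylindole, the presumed biosynthesis. The route copies this cycloaddition with X = CHO (methacrolein 8), the oxidation level at which a chiral Lewis acid can hold the dienophile.
4. Key disconnection: C5–C6 and C1–C2 together, 9 => diene 7 + 8. One step makes the ring, the trisubstituted alkene, the quaternary centre and its neighbour, in relative and absolute configuration.
5. 7 = 4 + dienylboronate 6, and 4 = 5-bromoindole 1 + isoprene 2 (C3 reverse prenylation), then Boc. Both indoles are bought, the cyclohexene (step 5) is the only ring made, and bromide 4 supplies both indole halves.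

Key step: step 5

Assumption: the sense of induction of the (S)-configured catalyst in step 5 is taken from the accepted pre-transition-state model for 2-substituted acroleins; both antipodes of the catalyst precursor are commercial, so the sense can be matched without changing the route.

**Step 1**
Reactants: 1 5-bromo-1H-indole; 2 isoprene (2-methylbuta-1,3-diene)
Product: 3 5-bromo-3-(2-methylbut-3-en-2-yl)-1H-indole
Conditions: [Rh(cod)Cl]2 (2.5 mol %), DTBM-SEGPHOS (5 mol %), CSA (10 mol %), 2 (excess), DCE, 60 °C, sealed tube
Reagents that add atoms: none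
Why: Rh–H-catalysed hydroheteroarylation of isoprene (reverse prenylation of indoles), in which Rh–H adds to the diene to give a 1,1-dimethyl-π-allyl-rhodium species that the free indole attacks through its most nucleophilic carbon C3 at the substituted allyl terminus, after which the ring rearomatises, the aryl bromide stays inert and no stereocentre is formed.

**Step 2**
Reactants: 3 5-bromo-3-(2-methylbut-3-en-2-yl)-1H-indole
Product: 4 tert-butyl 5-bromo-3-(2-methylbut-3-en-2-yl)-1H-indole-1-carboxylate
Conditions: Boc2O, DMAP (cat.), MeCN, rt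
Reagents that add atoms: di-tert-butyl dicarbonate, CC(C)(C)OC(=O)OC(=O)OC(C)(C)C
Why: DMAP-catalysed N-acylation (carbamate protection) of the indole N–H removes the acidic proton and damps the nucleophilicity of N1/C2 for the Lewis acid, carbanion and palladium steps ahead, and no stereocentre is involved.

**Step 3**
Reactants: 5 2-methylbut-1-en-3-yne
Product: 6 2-[(1E)-3-methylbuta-1,3-dien-1-yl]-4,4,5,5-tetramethyl-1,3,2-dioxaborolane
Conditions: HBpin, Cp2ZrHCl (5 mol %), CH2Cl2, rt
Reagents that add atoms: pinacolborane, [H]B1OC(C)(C)C(C)(C)O1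
Why: Zirconocene-hydride-catalysed syn-hydroboration of a terminal alkyne places boron on the terminal carbon and sets the (E)-alkene, the alkyne reacting much faster than the 1,1-disubstituted alkene.

**Step 4**
Reactants: 4 tert-butyl 5-bromo-3-(2-methylbut-3-en-2-yl)-1H-indole-1-carboxylate; 6 (E)-dienylboronate
Product: 7 tert-butyl 5-[(1E)-3-methylbuta-1,3-dien-1-yl]-3-(2-methylbut-3-en-2-yl)-1H-indole-1-carboxylate
Conditions: Pd(dppf)Cl2 (5 mol %), K3PO4, THF/H2O, 60 °C
Reagents that add atoms: none
Why: Suzuki–Miyaura sp2–sp2 coupling proceeds with retention of the (E)-alkenylboronate geometry, the phosphate base leaves the N-Boc group in place, and the temperature lies well below that needed for thermal dimerisation of the diene.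

**Step 5**
Reactants: 7 N-Boc dienylindole; 8 methacrolein (2-methylprop-2-enal)
Product: 9 tert-butyl 5-[(1S,6S)-6-formyl-3,6-dimethylcyclohex-2-en-1-yl]-3-(2-methylbut-3-en-2-yl)-1H-indole-1-carboxylate (indolyl and formyl cis)
Conditions: (S)-B-(o-tolyl) oxazaborolidine from (S)-α,α-diphenylprolinol (20 mol %), Tf2NH (17 mol %), 8 (5 equiv), CH2Cl2, −78 → −40 °C
Reagents that add atoms: none
Why: Boron of the cationic oxazaborolidine binds the formyl oxygen of 8, lowers the LUMO and enlarges its coefficient at the CH2 terminus, so that a concerted but asynchronous normal-demand [4π+2π] cycloaddition takes place in which the CH2–CH2 bond (C5–C6, diene terminus to enal β-carbon) is formed ahead of the hindered benzylic-to-quaternary bond (C2–C1). The closest known reaction type is the catalytic enantioselective Diels–Alder reaction of 2-substituted acroleins with acyclic dienes under chiral boron Lewis acids, and the step is the laboratory copy of the diene-plus-diene [4+2] dimerisation presumed for this skeleton. The cyclohexene is closed by intermolecular suprafacial–suprafacial cycloaddition, which creates both ring σ-bonds and moves the π-bond to C3=C4(Me) in the same event. Regioselectivity is secured twice by the substrate, because the aryl group on the one diene terminus (ortho rule) and the methyl group on the inner carbon next to the other (para rule) both place the largest HOMO coefficient on the free CH2 terminus. The relative configuration (indolyl cis to formyl) follows from the (E)-geometry of 7 and the endo position of the catalyst-bound formyl group, favoured by secondary orbital overlap and by avoidance of the aryl group that flanks the exo quadrant as is known for methacrolein with acyclic 1,3-disubstituted dienes, while the absolute configuration of both centres is set by the catalyst, whose B–O bond and formyl C–H···O contact hold the s-trans enal over one phenyl ring and leave only the Cα-Re face open, which should give the (1S,6S)-aldehyde. Chemoselectivity rests on 7 having one conjugated diene only, the vinyl group on the quaternary carbon being unactivated and free of allylic hydrogen and the Boc group suppressing the nucleophilicity and basicity of the indole toward enal and catalyst.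

**Step 6**
Reactants: 9 (1S,6S)-aldehyde
Product: 11 tert-butyl 5-[(1R,6R)-3,6-dimethyl-6-[(E)-2-(4,4,5,5-tetramethyl-1,3,2-dioxaborolan-2-yl)ethenyl]cyclohex-2-en-1-yl]-3-(2-methylbut-3-en-2-yl)-1H-indole-1-carboxylate, via lithium alkoxide adduct 10 (not isolated)
Conditions: CH2(Bpin)2, LiTMP, THF, 0 °C; then 9, −78 °C → rt
Reagents that add atoms: bis[(pinacolato)boryl]methane, CC1(C)OB(CB2OC(C)(C)C(C)(C)O2)OC1(C)C
Why: Boron–Wittig olefination, in which the α-boryl-stabilised carbanion adds to the non-enolisable aldehyde to give 10, whose syn B–O elimination runs through the rotamer that keeps the bulky quaternary ring carbon anti to the remaining boryl group and should therefore give the (E)-alkenylboronate, while both ring stereocentres stay untouched (same spatial arrangement, descriptors change by priority only).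

**Step 7**
Reactants: 11 (E)-alkenylboronate; 4 tert-butyl 5-bromo-3-(2-methylbut-3-en-2-yl)-1H-indole-1-carboxylate
Product: 12 bis-N-Boc target, di-tert-butyl carbamate of 13 at both indole nitrogens, (1R,6R), (E)
Conditions: Pd(OAc)2 (5 mol %), SPhos (10 mol %), K3PO4, THF/H2O, 50 °C
Reagents that add atoms: none
Why: Suzuki–Miyaura coupling with retention of alkene geometry joins the second copy of bromide 4, transmetalation at the unhindered alkenylboron terminus outrunning any Heck-type reaction of the hindered vinyl groups, and the stereocentres are not involved.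

**Step 8**
Reactants: 12 bis-N-Boc target
Product: 13 5-[(1R,6R)-3,6-dimethyl-6-{(E)-2-[3-(2-methylbut-3-en-2-yl)-1H-indol-5-yl]ethenyl}cyclohex-2-en-1-yl]-3-(2-methylbut-3-en-2-yl)-1H-indole (target)
Conditions: K2CO3, MeOH/THF, 40 °C
Reagents that add atoms: none
Why: Base-catalysed methanolysis of the two indole N-carbamates (acyl transfer from the good indolide leaving group) is a mild non-acidic deprotection that spares the acid-sensitive 3-tert-alkylindoles, all alkenes and both stereocentres.

**Compound list**

1 | 5-bromo-1H-indole | Brc1ccc2[nH]ccc2c1 | starting material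
2 | isoprene | C=CC(C)=C | starting material
3 | 5-bromo-3-(2-methylbut-3-en-2-yl)-1H-indole | C=CC(C)(C)c1c[nH]c2ccc(Br)cc12 | intermediate
4 | tert-butyl 5-bromo-3-(2-methylbut-3-en-2-yl)-1H-indole-1-carboxylate | C=CC(C)(C)c1cn(C(=O)OC(C)(C)C)c2ccc(Br)cc12 | intermediate
5 | 2-methylbut-1-en-3-yne | C=C(C)C#C | starting material
6 | 2-[(1E)-3-methylbuta-1,3-dien-1-yl]-4,4,5,5-tetramethyl-1,3,2-dioxaborolane | C=C(C)/C=C/B1OC(C)(C)C(C)(C)O1 | intermediate
7 | tert-butyl 5-[(1E)-3-methylbuta-1,3-dien-1-yl]-3-(2-methylbut-3-en-2-yl)-1H-indole-1-carboxylate | C=CC(C)(C)c1cn(C(=O)OC(C)(C)C)c2ccc(/C=C/C(C)=C)cc12 | intermediate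
8 | methacrolein | C=C(C)C=O | starting material
9 | tert-butyl 5-[(1S,6S)-6-formyl-3,6-dimethylcyclohex-2-en-1-yl]-3-(2-methylbut-3-en-2-yl)-1H-indole-1-carboxylate | O=C[C@@]1(C)CCC(C)=C[C@H]1c1ccc2n(C(=O)OC(C)(C)C)cc(C(C)(C)C=C)c2c1 | intermediate
10 | lithium alkoxide of tert-butyl 5-[(1S,6S)-6-[1-hydroxy-2,2-bis(pinacolboryl)ethyl]-3,6-dimethylcyclohex-2-en-1-yl]-3-(2-methylbut-3-en-2-yl)-1H-indole-1-carboxylate (carbinol carbon formed as either epimer and erased in the elimination) | [Li]OC(C(B1OC(C)(C)C(C)(C)O1)B1OC(C)(C)C(C)(C)O1)[C@@]1(C)CCC(C)=C[C@H]1c1ccc2n(C(=O)OC(C)(C)C)cc(C(C)(C)C=C)c2c1 | intermediate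
11 | tert-butyl 5-[(1R,6R)-3,6-dimethyl-6-[(E)-2-(pinacolboryl)ethenyl]cyclohex-2-en-1-yl]-3-(2-methylbut-3-en-2-yl)-1H-indole-1-carboxylate | CC1(C)OB(/C=C/[C@@]2(C)CCC(C)=C[C@H]2c2ccc3n(C(=O)OC(C)(C)C)cc(C(C)(C)C=C)c3c2)OC1(C)C | intermediate
12 | bis-N-Boc derivative of the target, (1R,6R), (E) | C=CC(C)(C)c1cn(C(=O)OC(C)(C)C)c2ccc(/C=C/[C@@]3(C)CCC(C)=C[C@H]3c3ccc4n(C(=O)OC(C)(C)C)cc(C(C)(C)C=C)c4c3)cc12 | intermediate
13 | 5-[(1R,6R)-3,6-dimethyl-6-{(E)-2-[3-(2-methylbut-3-en-2-yl)-1H-indol-5-yl]ethenyl}cyclohex-2-en-1-yl]-3-(2-methylbut-3-en-2-yl)-1H-indole | C=CC(C)(C)c1c[nH]c2ccc(/C=C/[C@@]3(C)CCC(C)=C[C@H]3c3ccc4[nH]cc(C(C)(C)C=C)c4c3)cc12 | target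

Total step count: 8. Longest linear sequence: 7 steps (1, 2, 4, 5, 6, 7, 8).

**Steps most likely to fail**

First, step 5.
- Risk: the endo/exo or facial discrimination may be incomplete with the large aryl group next to the forming quaternary centre, or the strongly acidic catalyst may trigger cationic oligomerisation of the electron-rich diene.
- Fallback: it sets out from 7 and comes back to the route at 12.
- Diene 7 is heated without any catalyst (toluene, BHT, 120 °C, sealed tube). Thermal [4+2] homodimerisation is known for (E)-1-arylbuta-1,3-dienes. It uses the CH2=C(Me) end of a second molecule of 7 as the dienophile and forms the same two ring bonds with the same regiochemistry.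
- After chromatography it should give the endo dimer as the racemate, that is 12 together with its mirror image, the (1S,6S)-configured bis-N-Boc dimer F1.
- Preparative HPLC on a chiral stationary phase delivers 12, and steps 6 and 7 are no longer needed.

Second, step 6.
- Risk: addition of the bulky gem-diboryl carbanion to the neopentyl-type formyl group may be slow, which would allow attack on the carbamate or erosion of the alkene geometry.
- Fallback: it sets out from 4 (and uses 9) and comes back to the route at 12, forming the C=C bond itself instead of the vinyl–aryl bond.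
- Stille-type hydroxymethylation of 4 (Bu3SnCH2OH, Pd(PPh3)4, dioxane, 90 °C) should give tert-butyl 5-(hydroxymethyl)-3-(2-methylbut-3-en-2-yl)-1H-indole-1-carboxylate F2.
- Appel bromination (CBr4, PPh3, CH2Cl2, 0 °C) should give tert-butyl 5-(bromomethyl)-3-(2-methylbut-3-en-2-yl)-1H-indole-1-carboxylate F3.
- Michaelis–Becker reaction (NaP(O)(OEt)2, THF, 0 °C) should give tert-butyl 5-[(diethoxyphosphoryl)methyl]-3-(2-methylbut-3-en-2-yl)-1H-indole-1-carboxylate F4.
- Horner–Wadsworth–Emmons reaction of F4 with aldehyde 9 (KHMDS, THF, −78 °C → rt) should give the (E)-alkene 12 directly, so that step 7 is not needed.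

Third, step 1.
- Risk: competing N-allylation or linear prenylation, and low conversion of the bromine-deactivated indole.
- Fallback: it sets out from 1 and comes back to the route at 4, replacing the nucleophilic role of C3 by a cross-coupling.
- Iodination at C3 (I2, KOH, DMF, rt) should give 5-bromo-3-iodo-1H-indole F5.
- Boc2O/DMAP should give tert-butyl 5-bromo-3-iodo-1H-indole-1-carboxylate F6.
- A ligand-controlled γ-selective Suzuki–Miyaura coupling with 3-methylbut-2-en-1-ylboronic acid pinacol ester (Pd(OAc)2, bulky biarylphosphine, K3PO4, THF/H2O, 40 °C) should react at the C–I bond in preference to the C–Br bond. It should deliver the allyl unit through its substituted terminus, giving 4.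

**Further compounds**

F1 | step 5 | (1S,6S)-configured bis-N-Boc dimer, mirror image of 12 | C=CC(C)(C)c1cn(C(=O)OC(C)(C)C)c2ccc(/C=C/[C@]3(C)CCC(C)=C[C@@H]3c3ccc4n(C(=O)OC(C)(C)C)cc(C(C)(C)C=C)c4c3)cc12
F2 | step 6 | tert-butyl 5-(hydroxymethyl)-3-(2-methylbut-3-en-2-yl)-1H-indole-1-carboxylate | C=CC(C)(C)c1cn(C(=O)OC(C)(C)C)c2ccc(CO)cc12
F3 | step 6 | tert-butyl 5-(bromomethyl)-3-(2-methylbut-3-en-2-yl)-1H-indole-1-carboxylate | C=CC(C)(C)c1cn(C(=O)OC(C)(C)C)c2ccc(CBr)cc12
F4 | step 6 | tert-butyl 5-[(diethoxyphosphoryl)methyl]-3-(2-methylbut-3-en-2-yl)-1H-indole-1-carboxylate | C=CC(C)(C)c1cn(C(=O)OC(C)(C)C)c2ccc(CP(=O)(OCC)OCC)cc12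
F5 | step 1 | 5-bromo-3-iodo-1H-indole | Ic1c[nH]c2ccc(Br)cc12
F6 | step 1 | tert-butyl 5-bromo-3-iodo-1H-indole-1-carboxylate | CC(C)(C)OC(=O)n1cc(I)c2cc(Br)ccc21
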